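The 2,2-dimethyl-2H-pyran ring is cut on both sides of its C3=C4 unit, which is recognised as acetylene. What remains at C2 is a tertiary carbon bound to O1, that is, a stabilised α-aryloxy radical, and C4a is a free C–H position ortho to O1 on the benzene ring. A redox-neutral photoredox decarboxylative (4+2) radical annulation therefore joins C2–C3 and C4–C4a in one operation and delivers the chromene at its final oxidation level. Its precursor is the N-acyloxyphthalimide of an aryloxyisobutyric acid, made by a Bargellini reaction on a commercial acetophenone. The (S)-carbinol is set last by asymmetric transfer hydrogenation of a 1,3-diketone.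

Key step: step 3

Remark: chromene numbering (O1, C2, C3, C4, C4a, C5 to C8, C8a) is used throughout, also for the "future" positions of open precursors. Diketone 14 is drawn as its diketo tautomer although the chelated enol should dominate.

Step 1
Reactants: 1 2',4'-dihydroxy-6'-methoxyacetophenone; 2 acetone; 3 chloroform
Product: 6 2-(4-acetyl-3-hydroxy-5-methoxyphenoxy)-2-methylpropanoic acid, via 2,2-dichloro-3,3-dimethyloxirane 4 (not isolated), via aryloxyisobutyryl chloride 5 (not isolated)
Conditions: NaOH (powder), CHCl3 (slow addition), acetone, 0 °C to reflux; then aq HCl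
Reagents that add atoms: sodium hydroxide [Na+].[OH-]
Why: Bargellini reaction, in which trichloromethanide adds to acetone, the alkoxide closes to gem-dichloroepoxide 4, and the unchelated, less hindered C4' phenoxide opens 4 at its tertiary carbon to acyl chloride 5, which hydroxide hydrolyses, as in the standard preparation of fibric acids from para-acylphenols.

Step 2
Reactants: 6 2-(4-acetyl-3-hydroxy-5-methoxyphenoxy)-2-methylpropanoic acid
Product: 7 1,3-dioxoisoindolin-2-yl 2-(4-acetyl-3-hydroxy-5-methoxyphenoxy)-2-methylpropanoate
Conditions: N-hydroxyphthalimide, DIC, DMAP (cat.), CH2Cl2, rt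
Reagents that add atoms: N-hydroxyphthalimide O=C1c2ccccc2C(=O)N1O
Why: Steglich-type carbodiimide esterification gives the redox-active ester, a routine derivatisation of tertiary fibric-type acids, and the chelated, hindered phenol should not compete with the more nucleophilic N-hydroxyphthalimide.

Step 3
Reactants: 7 1,3-dioxoisoindolin-2-yl 2-(4-acetyl-3-hydroxy-5-methoxyphenoxy)-2-methylpropanoate; 8 acetylene
Product: 11 1-(5-hydroxy-7-methoxy-2,2-dimethyl-2H-chromen-6-yl)ethan-1-one, via tertiary C2 radical 9 (not isolated), via vinyl C4 radical 10 (not isolated)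
Conditions: acetylene (1 atm, balloon), fac-Ir(ppy)3 (1 mol %), degassed acetone, blue LEDs (450 nm), rt
Reagents that add atoms: none
Why: Proposed new method: excited fac-Ir(ppy)3 transfers one electron to the N-acyloxyphthalimide of 7, which loses phthalimide anion and CO2 to give the tertiary, O1-stabilised radical 9 at C2; 9 adds to acetylene (C2–C3 bond), the σ-vinyl radical 10 attacks the free ortho carbon C4a (C4–C4a bond), tetravalent iridium oxidises the resulting cyclohexadienyl radical and phthalimide anion takes the proton, so the cycle is redox-neutral and the C3=C4 alkene arrives at its final oxidation level. The closest known reaction types are the photoredox decarboxylative (4+2) radical annulation of α-aryloxy N-acyloxyphthalimides with electron-poor alkenes to chromans, the radical cyclisation of aryl propargyl ethers to 2H-chromenes through the same kind of vinyl radical, and the peroxide-initiated addition of the 2-hydroxy-2-propyl radical to acetylene; what is new is acetylene as the two-carbon partner of an α-aryloxy radical. The only ring closed is the pyran ring, by a six-membered ortho (Ar2-6) homolytic aromatic substitution, 6-endo with respect to the C4a=C8a bond and helped by the gem-dimethyl effect, in preference to five-membered ipso attack at C8a, which would have to expel a high-energy alkoxyl radical. No stereocentre is formed and the ring enforces the Z alkene. The step needs site selectivity between the two carbons ortho to the ether oxygen: the chelated OH points toward the acetyl oxygen and leaves the future C4a open, whereas the acetyl group turns the methyl of the methoxy group toward the future C8, and attack there would wedge that methoxy group between the acetyl group and the new C4–H. It also needs capture of 9 by acetylene to outrun its oxidation to the oxocarbenium ion, which the high solubility of acetylene in acetone and the low catalyst loading should favour.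

Step 4
Reactants: 11 1-(5-hydroxy-7-methoxy-2,2-dimethyl-2H-chromen-6-yl)ethan-1-one; 12 benzoyl chloride
Product: 14 1-(5-hydroxy-7-methoxy-2,2-dimethyl-2H-chromen-6-yl)-3-phenylpropane-1,3-dione, via dilithium phenoxide-enolate 13 (not isolated)
Conditions: LiHMDS (3.5 equiv), THF, −78 to −10 °C; PhCOCl (1.0 equiv), −78 °C to rt; then aq HCl
Reagents that add atoms: none
Why: Claisen-type C-acylation of the doubly lithiated species 13 (the direct variant of the Baker–Venkataraman route) should give the diketone, since any benzoate formed at the phenoxide would reach the same product by base-induced acyl migration.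

Step 5
Reactants: 14 1-(5-hydroxy-7-methoxy-2,2-dimethyl-2H-chromen-6-yl)-3-phenylpropane-1,3-dione
Product: 15 (S)-3-hydroxy-1-(5-hydroxy-7-methoxy-2,2-dimethyl-2H-chromen-6-yl)-3-phenylpropan-1-one
Conditions: RuCl[(S,S)-TsDPEN](p-cymene) (1 mol %), HCO2H/Et3N (5:2), EtOAc, rt
Reagents that add atoms: none
Why: Noyori–Ikariya asymmetric transfer hydrogenation should reduce only the benzoyl carbonyl, because the other ketone is flanked by two ortho oxygen substituents, chelated by the C5–OH and electronically deactivated, and the (S,S)-catalyst delivers hydride to a phenyl ketone through its CH/π-organised transition state on the face that gives the (S)-carbinol.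

Compound list
1 | 2',4'-dihydroxy-6'-methoxyacetophenone | CC(=O)c1c(O)cc(O)cc1OC | starting material
2 | acetone | CC(C)=O | starting material
3 | chloroform | ClC(Cl)Cl | starting material
4 | 2,2-dichloro-3,3-dimethyloxirane | CC1(C)OC1(Cl)Cl | intermediate
5 | 2-(4-acetyl-3-hydroxy-5-methoxyphenoxy)-2-methylpropanoyl chloride | CC(=O)c1c(O)cc(OC(C)(C)C(=O)Cl)cc1OC | intermediate
6 | 2-(4-acetyl-3-hydroxy-5-methoxyphenoxy)-2-methylpropanoic acid | CC(=O)c1c(O)cc(OC(C)(C)C(=O)O)cc1OC | intermediate
7 | 1,3-dioxoisoindolin-2-yl 2-(4-acetyl-3-hydroxy-5-methoxyphenoxy)-2-methylpropanoate | CC(=O)c1c(O)cc(OC(C)(C)C(=O)ON2C(=O)c3ccccc3C2=O)cc1OC | intermediate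
8 | acetylene | C#C | starting material
9 | 2-(4-acetyl-3-hydroxy-5-methoxyphenoxy)propan-2-yl radical | CC(=O)c1c(O)cc(O[C](C)C)cc1OC | intermediate
10 | 3-(4-acetyl-3-hydroxy-5-methoxyphenoxy)-3-methylbut-1-en-1-yl radical | CC(=O)c1c(O)cc(OC(C)(C)C=[CH])cc1OC | intermediate
11 | 1-(5-hydroxy-7-methoxy-2,2-dimethyl-2H-chromen-6-yl)ethan-1-one | COc1cc2c(c(O)c1C(C)=O)C=CC(C)(C)O2 | intermediate
12 | benzoyl chloride | O=C(Cl)c1ccccc1 | starting material
13 | dilithium phenoxide-enolate of 11 | [Li+].[Li+].C=C([O-])c1c([O-])c2c(cc1OC)OC(C)(C)C=C2 | intermediate
14 | 1-(5-hydroxy-7-methoxy-2,2-dimethyl-2H-chromen-6-yl)-3-phenylpropane-1,3-dione | COc1cc2c(c(O)c1C(=O)CC(=O)c1ccccc1)C=CC(C)(C)O2 | intermediate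
15 | (S)-3-hydroxy-1-(5-hydroxy-7-methoxy-2,2-dimethyl-2H-chromen-6-yl)-3-phenylpropan-1-one | COc1cc2c(c(O)c1C(=O)C[C@H](O)c1ccccc1)C=CC(C)(C)O2 | target

Total step count: 5. Longest linear sequence: 5.

Steps most likely to fail

Step 3 (labelled step).
- **What may go wrong:** Acetylene may capture the tertiary radical too slowly, so that the radical is oxidised and loses a proton before any C–C bond forms. Cyclisation may also leak to the other ortho carbon, the vinyl radical may abstract hydrogen from the solvent, or the catalyst may sensitise electrocyclic opening of the chromene.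
- **Fallback (known chemistry, from 7 back to 11):** Compound 7 is irradiated under the same kind of photoredox catalysis with phenyl vinyl sulfone in place of acetylene. This is the established (4+2) radical annulation with an electron-poor alkene. Both radical steps are then polarity-matched: the nucleophilic C2 radical adds to the acceptor, and the electrophilic α-sulfonyl radical attacks the electron-rich ring. The product should be racemic 1-[5-hydroxy-7-methoxy-2,2-dimethyl-4-(phenylsulfonyl)chroman-6-yl]ethan-1-one F1. DBU in MeCN should then remove benzenesulfinate by phenoxide-assisted elimination, in the way 2-(sulfonylmethyl)phenols lose sulfinate, and install the C3=C4 alkene of 11.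

Step 5.
- **What may go wrong:** The strongly enolised diketone may be reduced only sluggishly, or hydride may go to the wrong carbonyl or to both. Acid may induce cyclodehydration through the C5–OH, and retro-aldol equilibration may erode the enantiomeric purity.
- **Fallback (from 11 back to 15, bypassing 14):** Claisen–Schmidt condensation of 11 with benzaldehyde (KOH, EtOH) should give (E)-1-(5-hydroxy-7-methoxy-2,2-dimethyl-2H-chromen-6-yl)-3-phenylprop-2-en-1-one F2. Enantioselective conjugate borylation follows (CuCl, NaOtBu, a Josiphos-type ligand, B2pin2, MeOH, THF). The ligand enantiomer is chosen to deliver the (S)-configured β-boryl ketone (S)-1-(5-hydroxy-7-methoxy-2,2-dimethyl-2H-chromen-6-yl)-3-phenyl-3-(4,4,5,5-tetramethyl-1,3,2-dioxaborolan-2-yl)propan-1-one F3. Oxidation with NaBO3·4H2O in THF/H2O proceeds with retention and should give 15.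

Step 1.
- **What may go wrong:** The chelated phenoxide may also be alkylated, carbene-type attack may occur on the electron-rich ring, or the acetyl group may undergo aldol condensation with acetone.
- **Fallback (from 1 back to 6):** Under weak base only the unchelated phenol is ionised. Alkylation of 1 with ethyl 2-bromo-2-methylpropanoate (K2CO3, DMF, 60 °C) should therefore give ethyl 2-(4-acetyl-3-hydroxy-5-methoxyphenoxy)-2-methylpropanoate F4. Saponification with LiOH in THF/H2O followed by acidification should give 6.

Further compounds
F1 | step 3 | racemic 1-[5-hydroxy-7-methoxy-2,2-dimethyl-4-(phenylsulfonyl)chroman-6-yl]ethan-1-one | COc1cc2c(c(O)c1C(C)=O)C(S(=O)(=O)c1ccccc1)CC(C)(C)O2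
F2 | step 5 | (E)-1-(5-hydroxy-7-methoxy-2,2-dimethyl-2H-chromen-6-yl)-3-phenylprop-2-en-1-one | COc1cc2c(c(O)c1C(=O)/C=C/c1ccccc1)C=CC(C)(C)O2
F3 | step 5 | (S)-1-(5-hydroxy-7-methoxy-2,2-dimethyl-2H-chromen-6-yl)-3-phenyl-3-(4,4,5,5-tetramethyl-1,3,2-dioxaborolan-2-yl)propan-1-one | COc1cc2c(c(O)c1C(=O)C[C@H](B1OC(C)(C)C(C)(C)O1)c1ccccc1)C=CC(C)(C)O2
F4 | step 1 | ethyl 2-(4-acetyl-3-hydroxy-5-methoxyphenoxy)-2-methylpropanoate | CCOC(=O)C(C)(C)Oc1cc(O)c(C(C)=O)c(OC)c1
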